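The ten-membered carbocycle is closed by an anionic oxy-Cope ring expansion of a cyclohexanol grown from a furan Diels–Alder cage (17 steps, longest linear sequence 15).

Everything rests on one disconnection: the C3–C4 bond of the ten-membered carbocycle (ring carbons C1–C10; C1 = enoate CH, C6 = lactone carbinol, C10 = ester-bearing carbon) is the σ-bond formed in an anionic oxy-Cope ring expansion. A trans-1,2-dialkenylcyclohexanol (ring C1, C6, C7, C8, C9, C10; vinyl on C1, (E)-3-silyloxypropenyl on carbinol C6) rearranges through a chair: C1–C6 breaks, the ten-membered ring closes, C4 is set and C6 becomes the ketone that later carries the lactone oxygen. The step exploits the 3-oxy-1,5-diene pattern latent between the C6 oxygen and the C1 alkene terminus. The cyclohexanol, with C7 and C8 in place, is grown from a furan Diels–Alder cage.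

Key step: step 12

Labels used throughout: C11, C12, C13 = lactone α-carbon, carbonyl and methylene; C14 = ester carbon on C10; C15 = hydroxymethyl carbon on C4; O6 and O8 = oxygens on C6 and C8. β = the ring face that carries C11 on C7 (also O8 and, in the target, C15); α = the opposite face (O6 in the target). These labels are carried back into the six-membered-ring intermediates.
Remark: 3-acryloyl-1,3-oxazolidin-2-one is taken as a commercial starting material. t-Bu-box = 2,2'-(propane-2,2-diyl)bis(4-tert-butyl-4,5-dihydro-1,3-oxazole).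

Step 1
Reactants: 1 furan; 2 3-acryloyl-1,3-oxazolidin-2-one
Product: 3 3-[(1R,2R,4R)-7-oxabicyclo[2.2.1]hept-5-ene-2-carbonyl]-1,3-oxazolidin-2-one (endo adduct)
Conditions: [Cu((R,R)-t-Bu-box)](SbF6)2 (5 mol %), CH2Cl2, −78 °C
Reagents that add atoms: none
Why: Asymmetric Diels–Alder reaction in which the imide chelates divalent copper inside the chiral bis(oxazoline) pocket, so furan should add endo to one face and set C8 (with C1 and C10); the (R,R) ligand is chosen for the (1R,2R,4R) adduct.

Step 2
Reactants: 3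
Product: 5 iodolactone (6-endo-O to 2-endo-C14 γ-lactone of the 7-oxanorbornane with a 5-exo iodide on C7), via carboxylic acid 4 (not isolated)
Conditions: LiOH, H2O2, THF–H2O, 0 °C; Na2SO3; then NaHCO3, I2, KI, H2O–CH2Cl2, 0 °C to rt
Reagents that add atoms: hydrogen peroxide, OO; iodine, II
Why: Hydroperoxide cleavage of the imide followed by iodolactonisation, in which the endo carboxylate can only reach C6 from the endo (α) face while iodine sits exo (β) on C7, so O6 and the C7 handle are placed regio- and stereospecifically.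

Step 3
Reactants: 5
Product: 6 5-exo-allyl lactone (allyl on C7, β)
Conditions: allylSnBu3, AIBN (cat.), PhH, 80 °C
Reagents that add atoms: allyltributylstannane, C=CC[Sn](CCCC)(CCCC)CCCC
Why: Keck radical allylation in which the C7 radical is trapped on the open exo face of the cage, away from the endo lactone, so C11 should end up cis to the bridging O8.

Step 4
Reactants: 6
Product: 7 5-exo-(2,2-dimethoxyethyl) lactone
Conditions: O3, CH2Cl2–MeOH, −78 °C; TsOH (cat.), rt; Me2S
Reagents that add atoms: methanol, CO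
Why: Ozonolysis in methanol with acid-catalysed acetalisation and reductive work-up masks C12 as a base-stable dimethyl acetal, and no other alkene is present at this stage.

Step 5
Reactants: 7
Product: 9 5-exo-(2,2-dimethoxyethyl)-6-oxo-7-oxabicyclo[2.2.1]heptane-2-endo-carboxylic acid, via lithium hydroxy carboxylate 8 (not isolated)
Conditions: LiOH, THF–H2O, rt; then TEMPO (cat.), KBr (cat.), NaOCl, NaHCO3, H2O–MeCN, 0 °C; 1 M HCl to pH 3, 0 °C
Reagents that add atoms: lithium hydroxide, [Li+].[OH-]
Why: Saponification gives a hydroxy carboxylate that cannot undergo β-elimination (the lactone α-carbon is a bridgehead and the carboxylate is not enolisable), and oxoammonium (TEMPO/hypochlorite) oxidation turns the C6 carbinol into the ketone while O8 stays locked in the ether bridge.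

Step 6
Reactants: 10 prop-2-yn-1-ol
Product: 11 tert-butyl(diphenyl)(prop-2-yn-1-yloxy)silane
Conditions: TBDPSCl, imidazole, DMF, rt
Reagents that add atoms: tert-butyl(chloro)diphenylsilane, CC(C)(C)[Si](Cl)(c1ccccc1)c1ccccc1
Why: Standard silylation of a primary alcohol, giving an acid- and base-robust protecting group for the future C15 hydroxyl.

Step 7
Reactants: 11
Product: 12 tert-butyl{[(2E)-3-iodoprop-2-en-1-yl]oxy}diphenylsilane
Conditions: Cp2Zr(H)Cl, THF, rt; then I2, 0 °C
Reagents that add atoms: iodine, II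
Why: Hydrozirconation adds Zr–H syn with zirconium on the terminal carbon, and iodinolysis with retention gives the (E)-alkenyl iodide.

Step 8
Reactants: 9; 12
Product: 14 methyl ester of the 6-endo-hydroxy-6-exo-[(E)-3-silyloxyprop-1-enyl] cage acid, via hydroxy acid 13 (not isolated)
Conditions: 9: LiHMDS (1.0 equiv), THF, −78 °C; 12: t-BuLi (2 equiv), Et2O, −78 °C, then CeCl3, THF; combine at −78 °C; AcOH; then TMSCHN2, PhMe–MeOH, 0 °C
Reagents that add atoms: (trimethylsilyl)diazomethane, C[Si](C)(C)C=[N+]=[N-]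
Why: Organocerium 1,2-addition (low basicity, so no enolisation or loss of the ether bridge) in which the alkenyl group should enter from the exo (β) face because the endo face is blocked by the C10 endo carboxylate, fixing the C6 carbinol (O6 α, alkenyl β) for the key step; esterification follows.

Step 9
Reactants: 14
Product: 15 methyl cyclohex-1-ene-1-carboxylate (C10=C1) with 6α-OH and 6β-alkenyl, 7β-(2,2-dimethoxyethyl), 8β-OH
Conditions: LiHMDS (3.2 equiv), THF, −78 to 0 °C (inverse addition); AcOH
Reagents that add atoms: none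
Why: E1cB opening of the 7-oxanorbornane, in which the C10 ester enolate expels the bridging oxygen from C1 (the only β-leaving group), giving the C10=C1 enoate and free O8–H without touching C7 or C8; any lactone formed from the tertiary alkoxide is reopened by the methoxide it releases.

Step 10
Reactants: 15
Product: 16 methyl cyclohexanecarboxylate with 1α-vinyl, 6α-OH and 6β-alkenyl, 7β-(2,2-dimethoxyethyl), 8β-OH, 10α-CO2Me (cis to vinyl)
Conditions: vinylMgBr (6 equiv), CuBr·SMe2 (20 mol %), TMSCl, THF, −78 to −30 °C; aq. NH4Cl; K2CO3, MeOH, 0 °C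
Reagents that add atoms: vinylmagnesium bromide, C=C[Mg]Br
Why: Copper-catalysed, TMSCl-accelerated conjugate addition in which the β face of C1 is screened by the β-alkenyl group on C6 and the C7 side chain and the α-alkoxide on C6 can guide the cuprate, so vinyl is expected α (trans to the alkenyl group), with kinetic protonation placing CO2Me cis to vinyl.

Step 11
Reactants: 16
Product: 18 carboxylic acid with 10β-CO2H (trans to vinyl), via trans methyl ester 17 (not isolated)
Conditions: NaOMe (cat.), MeOH, rt; then LiOH, H2O, 45 °C; AcOH to pH 5, 0 °C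
Reagents that add atoms: lithium hydroxide, [Li+].[OH-]
Why: Methoxide equilibration moves C14 to the equatorial position trans to vinyl and saponification then gives a carboxylate, which in the key step has no acidic α-hydrogen and no electrophilic carbonyl.

Step 12
Reactants: 18
Product: 22 methyl (E)-cyclodec-2-ene-1-carboxylate with C1=C2, 4β-CH2OTBDPS, 6-oxo, 7β-(2,2-dimethoxyethyl), 8β-OH, 10β-CO2Me, via tripotassium salt 19 (not isolated), via tripotassium enolate 20 (not isolated), via keto acid 21 (not isolated)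
Conditions: KH (3.5 equiv), 18-crown-6 (3.5 equiv), THF, 0 °C to rt; AcOH, −78 °C; then TMSCHN2, PhMe–MeOH, 0 °C
Reagents that add atoms: (trimethylsilyl)diazomethane, C[Si](C)(C)C=[N+]=[N-]
Why: Salt 19 holds the C1 vinyl and C6 alkenyl groups trans-diequatorial with the C6 alkoxide axial and undergoes an anionic oxy-Cope [3,3]-sigmatropic shift through a chair transition state in which C1–C6 breaks as C3–C4 forms. The closest known reaction type is the alkoxide-accelerated oxy-Cope ring expansion of trans-1,2-divinylcyclohexanols to cyclodec-5-enones. The ten-membered carbocycle closes by this concerted four-atom ring expansion rather than by an end-to-end cyclisation, and it is driven by formation of the C5=C6 enolate. C4 is the only new stereocentre: the chair, the pseudo-equatorial (E)-CH2OSi terminus and the relative configuration of C1 and C6 (both fixed against C7 and C8 in the cage) should place C15 on the β face, cis to C11. The step needs periselectivity and a chair rather than a boat: no second 1,5-diene exists because the C7 side chain is saturated, the diequatorial chair is the ground-state conformer, and the carboxylate and secondary alkoxide carry neither an acidic hydrogen nor an electrophilic site. Cold acetic acid quench and methylation of the acid then give the β-hydroxy keto ester.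

Step 13
Reactants: 22
Product: 23 6α-hydroxy 8β-isobutyrate (C6 reduced, O8 acylated)
Conditions: SmI2 (0.3 equiv), i-PrCHO (8 equiv), THF, −10 °C
Reagents that add atoms: 2-methylpropanal, CC(C)C=O
Why: Evans–Tishchenko reduction in which the samarium-bound hemiacetal of O8 and the aldehyde delivers hydride intramolecularly to C6, which should give the 1,3-anti 6α-alcohol and leave O8 as its isobutyrate in the same operation, so the two oxygens are differentiated.

Step 14
Reactants: 23
Product: 25 trans-fused 6α,12-γ-lactone (C11 still CH2; C1=C2 alkene, 10β-CO2Me), via lactol 24 (not isolated)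
Conditions: PPTS, acetone–H2O, 40 °C; then TEMPO (cat.), PhI(OAc)2, CH2Cl2, rt
Reagents that add atoms: water, O
Why: Acetal hydrolysis closes the five-membered lactol onto the only free hydroxyl (O6) and oxoammonium oxidation of the lactol gives the lactone, with no other oxidisable alcohol present.

Step 15
Reactants: 25
Product: 26 conjugated (E)-enoate lactone (C1=C10)
Conditions: DBU, PhMe, 60 °C
Reagents that add atoms: none
Why: Base-mediated 1,3-prototropic shift through the dienolate moves the strained trans C1=C2 alkene into conjugation, and the ring-cis trisubstituted (E)-enoate is expected as the thermodynamic isomer.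

Step 16
Reactants: 26
Product: 29 α-methylene lactone TBDPS ether, via Mannich base 27 (not isolated), via ammonium iodide 28 (not isolated)
Conditions: LDA (1.05 equiv), THF, −78 °C; CH2=NMe2+ I−, −78 to 0 °C; MeI, MeOH; aq. NaHCO3, EtOAc, rt
Reagents that add atoms: N,N-dimethylmethyleneiminium iodide, C=[N+](C)C.[I-]
Why: Eschenmoser-type α-methylenation, that is kinetic lactone enolate, Mannich reaction, N-methylation and β-elimination, installs C13 on the most accessible α-CH2.

Step 17
Reactants: 29
Product: 30 target CNP0251148.1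
Conditions: HF·pyridine, pyridine–THF, 0 °C to rt
Reagents that add atoms: none
Why: Buffered fluoride desilylation frees the C15 hydroxyl without base or nucleophile that could attack the α-methylene lactone or the esters.

Compound list
1 | furan | c1ccoc1 | starting material
2 | 3-acryloyl-1,3-oxazolidin-2-one | C=CC(=O)N1CCOC1=O | starting material
3 | 3-[(1R,2R,4R)-7-oxabicyclo[2.2.1]hept-5-ene-2-carbonyl]-1,3-oxazolidin-2-one (endo) | O=C([C@@H]1C[C@@H]2C=C[C@H]1O2)N1CCOC1=O | intermediate
4 | (1R,2R,4R)-7-oxabicyclo[2.2.1]hept-5-ene-2-carboxylic acid (endo) | OC(=O)[C@@H]1C[C@@H]2C=C[C@H]1O2 | intermediate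
5 | 5-exo-iodo-6-endo-hydroxy-7-oxabicyclo[2.2.1]heptane-2-endo-carboxylic acid γ-lactone | O=C1O[C@H]2[C@H](I)[C@H]3C[C@@H]1[C@@H]2O3 | intermediate
6 | 5-exo-allyl analogue of 5 | O=C1O[C@H]2[C@H](CC=C)[C@H]3C[C@@H]1[C@@H]2O3 | intermediate
7 | 5-exo-(2,2-dimethoxyethyl) analogue of 5 | O=C1O[C@H]2[C@H](CC(OC)OC)[C@H]3C[C@@H]1[C@@H]2O3 | intermediate
8 | lithium 5-exo-(2,2-dimethoxyethyl)-6-endo-hydroxy-7-oxabicyclo[2.2.1]heptane-2-endo-carboxylate | [Li+].[O-]C(=O)[C@@H]1C[C@H]2O[C@@H]1[C@@H](O)[C@@H]2CC(OC)OC | intermediate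
9 | 5-exo-(2,2-dimethoxyethyl)-6-oxo-7-oxabicyclo[2.2.1]heptane-2-endo-carboxylic acid | OC(=O)[C@@H]1C[C@H]2O[C@@H]1C(=O)[C@@H]2CC(OC)OC | intermediate
10 | prop-2-yn-1-ol | C#CCO | starting material
11 | tert-butyl(diphenyl)(prop-2-yn-1-yloxy)silane | C#CCO[Si](c1ccccc1)(c1ccccc1)C(C)(C)C | intermediate
12 | tert-butyl{[(2E)-3-iodoprop-2-en-1-yl]oxy}diphenylsilane | I/C=C/CO[Si](c1ccccc1)(c1ccccc1)C(C)(C)C | intermediate
13 | 6-exo-[(E)-3-(TBDPS-oxy)prop-1-enyl]-6-endo-hydroxy-5-exo-(2,2-dimethoxyethyl)-7-oxabicyclo[2.2.1]heptane-2-endo-carboxylic acid | OC(=O)[C@@H]1C[C@H]2O[C@@H]1[C@](O)(/C=C/CO[Si](c3ccccc3)(c3ccccc3)C(C)(C)C)[C@@H]2CC(OC)OC | intermediate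
14 | methyl ester of 13 | COC(=O)[C@@H]1C[C@H]2O[C@@H]1[C@](O)(/C=C/CO[Si](c3ccccc3)(c3ccccc3)C(C)(C)C)[C@@H]2CC(OC)OC | intermediate
15 | methyl 3α,5β-dihydroxy-4β-(2,2-dimethoxyethyl)-3β-[(E)-3-(TBDPS-oxy)prop-1-enyl]cyclohex-1-ene-1-carboxylate (C10=C1; C6, C7, C8 = ring positions 3, 4, 5) | COC(=O)C1=C[C@](O)(/C=C/CO[Si](c2ccccc2)(c2ccccc2)C(C)(C)C)[C@H](CC(OC)OC)[C@H](O)C1 | intermediate
16 | methyl cyclohexanecarboxylate: 1α-vinyl, 6α-OH/6β-alkenyl, 7β-(2,2-dimethoxyethyl), 8β-OH, 10α-CO2Me | COC(=O)[C@@H]1C[C@@H](O)[C@@H](CC(OC)OC)[C@@](O)(/C=C/CO[Si](c2ccccc2)(c2ccccc2)C(C)(C)C)[C@@H]1C=C | intermediate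
17 | C10 epimer of 16 (10β-CO2Me, trans to vinyl) | COC(=O)[C@H]1C[C@@H](O)[C@@H](CC(OC)OC)[C@@](O)(/C=C/CO[Si](c2ccccc2)(c2ccccc2)C(C)(C)C)[C@@H]1C=C | intermediate
18 | carboxylic acid of 17 | OC(=O)[C@H]1C[C@@H](O)[C@@H](CC(OC)OC)[C@@](O)(/C=C/CO[Si](c2ccccc2)(c2ccccc2)C(C)(C)C)[C@@H]1C=C | intermediate
19 | tripotassium salt of 18 (carboxylate, C6 alkoxide, C8 alkoxide) | [K+].[K+].[K+].[O-]C(=O)[C@H]1C[C@@H]([O-])[C@@H](CC(OC)OC)[C@@]([O-])(/C=C/CO[Si](c2ccccc2)(c2ccccc2)C(C)(C)C)[C@@H]1C=C | intermediate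
20 | tripotassium salt of the ring-expanded C5=C6 enolate (carboxylate, enolate, C8 alkoxide) | [K+].[K+].[K+].[O-]C(=O)[C@@H]1/C=C/C[C@H](CO[Si](c2ccccc2)(c2ccccc2)C(C)(C)C)C=C([O-])[C@H](CC(OC)OC)[C@H]([O-])C1 | intermediate
21 | ten-membered keto acid: C1=C2 (E), 4β-CH2OTBDPS, 6-oxo, 7β-(2,2-dimethoxyethyl), 8β-OH, 10β-CO2H | OC(=O)[C@@H]1/C=C/C[C@H](CO[Si](c2ccccc2)(c2ccccc2)C(C)(C)C)CC(=O)[C@H](CC(OC)OC)[C@H](O)C1 | intermediate
22 | methyl ester of 21 | COC(=O)[C@@H]1/C=C/C[C@H](CO[Si](c2ccccc2)(c2ccccc2)C(C)(C)C)CC(=O)[C@H](CC(OC)OC)[C@H](O)C1 | intermediate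
23 | 6α-hydroxy-8β-isobutyryloxy ester (from 22) | COC(=O)[C@@H]1/C=C/C[C@H](CO[Si](c2ccccc2)(c2ccccc2)C(C)(C)C)C[C@@H](O)[C@H](CC(OC)OC)[C@H](OC(=O)C(C)C)C1 | intermediate
24 | 6α,12-lactol (C12 hemiacetal, both anomers) | C1C(O)O[C@@H]2C[C@@H](CO[Si](c3ccccc3)(c3ccccc3)C(C)(C)C)C/C=C/[C@@H](C(=O)OC)C[C@@H](OC(=O)C(C)C)[C@@H]12 | intermediate
25 | 6α,12-lactone with C1=C2 (E) and 10β-CO2Me | C1C(=O)O[C@@H]2C[C@@H](CO[Si](c3ccccc3)(c3ccccc3)C(C)(C)C)C/C=C/[C@@H](C(=O)OC)C[C@@H](OC(=O)C(C)C)[C@@H]12 | intermediate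
26 | 6α,12-lactone with conjugated C1=C10 (E) methyl ester | C1C(=O)O[C@@H]2C[C@@H](CO[Si](c3ccccc3)(c3ccccc3)C(C)(C)C)CC/C=C(/C(=O)OC)C[C@@H](OC(=O)C(C)C)[C@@H]12 | intermediate
27 | C11-(dimethylaminomethyl) lactone (C11 epimers) | CN(C)CC1C(=O)O[C@@H]2C[C@@H](CO[Si](c3ccccc3)(c3ccccc3)C(C)(C)C)CC/C=C(/C(=O)OC)C[C@@H](OC(=O)C(C)C)[C@@H]12 | intermediate
28 | C11-(trimethylammoniomethyl) lactone iodide | [I-].C[N+](C)(C)CC1C(=O)O[C@@H]2C[C@@H](CO[Si](c3ccccc3)(c3ccccc3)C(C)(C)C)CC/C=C(/C(=O)OC)C[C@@H](OC(=O)C(C)C)[C@@H]12 | intermediate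
29 | 15-O-TBDPS ether of the target | C=C1C(=O)O[C@@H]2C[C@@H](CO[Si](c3ccccc3)(c3ccccc3)C(C)(C)C)CC/C=C(/C(=O)OC)C[C@@H](OC(=O)C(C)C)[C@@H]12 | intermediate
30 | CNP0251148.1 | C=C1C(=O)O[C@@H]2C[C@@H](CO)CC/C=C(/C(=O)OC)C[C@@H](OC(=O)C(C)C)[C@@H]12 | target

Total step count: 17. Longest linear sequence: 15 (steps 1–5 and 8–17; steps 6–7 make the alkenyl iodide).

Steps most likely to fail

Step 12 (key step). The tris-anion may rearrange sluggishly because of ion pairing of three potassium centres, which would let fragmentation–recombination or proton shuffling compete and erode control at C4. The fallback runs the rearrangement on a less charged substrate and sets out from 16. TBSOTf with 2,6-lutidine silylates only the secondary O8, giving the 8-O-TBS ester F4. NaOMe and then LiOH give the trans acid F5. KH (2.2 equiv) with 18-crown-6 rearranges the bis-anion, and TMSCHN2 gives the 8-O-TBS keto ester F6. HF·pyridine at 0 °C removes the secondary silyl group and the route is rejoined at 22.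

Step 10. Conjugate addition at a β-carbon flanked by a fully substituted carbinol carbon may be slow, so attack at the ester carbonyl or loss of facial control can take over. The fallback uses a more electrophilic acceptor and sets out from 15. DIBAL-H at −78 °C reduces the ester to the allylic alcohol F1. MnO2 oxidises only the primary allylic hydroxyl to the enal F2. Lithium divinylcuprate with TMSCl adds 1,4, and Et3N equilibration gives the trans aldehyde F3. NaClO2, NaH2PO4 and 2-methylbut-2-ene (Pinnick oxidation) convert F3 into acid 18, where the route is rejoined.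

Step 16. Lactone enolisation may be accompanied by deprotonation at the γ-positions of the enoate or at the isobutyrate, leading to aminomethylation at the wrong carbon. The fallback methylenates at the lactol oxidation level without strong base and sets out from 23. DBU moves the alkene into conjugation to give the conjugated hydroxy acetal F7. PPTS in wet acetone closes the lactol F8. N,N-dimethylmethyleneiminium iodide with Et3N (Mannich methylenation of the ring-opened aldehyde form) gives the α-methylene lactol F9. MnO2 oxidises this allylic lactol to 29, where the route is rejoined.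

Further compounds
F1 | step 10 | allylic alcohol from 15 (C14 = CH2OH) | OCC1=C[C@](O)(/C=C/CO[Si](c2ccccc2)(c2ccccc2)C(C)(C)C)[C@H](CC(OC)OC)[C@H](O)C1
F2 | step 10 | enal from F1 (C14 = CHO) | O=CC1=C[C@](O)(/C=C/CO[Si](c2ccccc2)(c2ccccc2)C(C)(C)C)[C@H](CC(OC)OC)[C@H](O)C1
F3 | step 10 | 1α-vinyl 10β-carbaldehyde (trans) | O=C[C@H]1C[C@@H](O)[C@@H](CC(OC)OC)[C@@](O)(/C=C/CO[Si](c2ccccc2)(c2ccccc2)C(C)(C)C)[C@@H]1C=C
F4 | step 12 | 8-O-TBS ether of 16 | COC(=O)[C@@H]1C[C@@H](O[Si](C)(C)C(C)(C)C)[C@@H](CC(OC)OC)[C@@](O)(/C=C/CO[Si](c2ccccc2)(c2ccccc2)C(C)(C)C)[C@@H]1C=C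
F5 | step 12 | 8-O-TBS ether of acid 18 | OC(=O)[C@H]1C[C@@H](O[Si](C)(C)C(C)(C)C)[C@@H](CC(OC)OC)[C@@](O)(/C=C/CO[Si](c2ccccc2)(c2ccccc2)C(C)(C)C)[C@@H]1C=C
F6 | step 12 | 8-O-TBS ether of keto ester 22 | COC(=O)[C@@H]1/C=C/C[C@H](CO[Si](c2ccccc2)(c2ccccc2)C(C)(C)C)CC(=O)[C@H](CC(OC)OC)[C@H](O[Si](C)(C)C(C)(C)C)C1
F7 | step 16 | conjugated (C1=C10) isomer of 23 | COC(OC)C[C@H]1[C@H](O)C[C@@H](CO[Si](c2ccccc2)(c2ccccc2)C(C)(C)C)CC/C=C(/C(=O)OC)C[C@H]1OC(=O)C(C)C
F8 | step 16 | 6α,12-lactol with conjugated ester | C1C(O)O[C@@H]2C[C@@H](CO[Si](c3ccccc3)(c3ccccc3)C(C)(C)C)CC/C=C(/C(=O)OC)C[C@@H](OC(=O)C(C)C)[C@@H]12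
F9 | step 16 | α-methylene lactol | C=C1C(O)O[C@@H]2C[C@@H](CO[Si](c3ccccc3)(c3ccccc3)C(C)(C)C)CC/C=C(/C(=O)OC)C[C@@H](OC(=O)C(C)C)[C@@H]12
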